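**Strategy.** Everything rests on cutting the side chain between C7' (the CH2 three carbons beyond the C4' branch) and C8' (the methine carrying the next methyl branch). The key step couples, under copper catalysis, the primary Grignard reagent of a fully assembled (2S,4'S)-chromenyl bromide with (S)-6-methylheptan-2-yl tosylate: SN2 inversion at the secondary carbon forges C7'–C8' and sets 8'R in one operation. It exploits that C8' is an unfunctionalised CH(CH3) centre, remote from the 2H-chromene ring (O1–C2–C3=C4 fused to the arene), whose C3=C4 alkene and silylated C6 phenol ignore alkylcopper species. The precursor is the C6-silylated chromene carrying a 7-bromo-4-methylheptyl chain on C2.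

Key step: step 13

Assumption: in step 11 the (S,S)-ligand is taken to be the enantiomer that gives the 3S ether from the (E)-carbonate; the sense is fixed by the ligand alone, so the (R,R)-ligand would be used instead if the first run shows the opposite sense.

Side-chain carbons are numbered C1'–C13' from the carbon attached to C2. Several intermediates carry an S descriptor at the carbon that becomes C4'R; the spatial arrangement never changes, only the CIP ranking of the two chain arms.

**Step 1**
Reactants: 1 (S)-propylene oxide; 2 isopentylmagnesium bromide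
Product: 3 (2S)-6-methylheptan-2-ol
Conditions: CuI (10 mol %), THF, −30 → 0 °C; aq. NH4Cl
Reagents that add atoms: none
Why: Copper-catalysed Grignard opening of a terminal epoxide takes place at the unsubstituted CH2, so the C–O stereocentre of 1 is carried over unchanged (S).

**Step 2**
Reactants: 3 (2S)-6-methylheptan-2-ol
Product: 4 (2S)-6-methylheptan-2-yl 4-methylbenzenesulfonate
Conditions: TsCl, pyridine, DMAP (cat.), CH2Cl2, 0 °C → rt
Reagents that add atoms: p-toluenesulfonyl chloride, Cc1ccc(cc1)S(Cl)(=O)=O
Why: O-Sulfonylation forms only the O–S bond, so the carbinol configuration is retained and a leaving group for later inversion is installed.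

**Step 3**
Reactants: 5 2,5-dimethylbenzene-1,4-diol
Product: 6 2,5-dimethyl-4-[(triisopropylsilyl)oxy]phenol
Conditions: TIPSCl (1.0 equiv), imidazole, DMF, 0 °C → rt, argon
Reagents that add atoms: triisopropylsilyl chloride, CC(C)[Si](Cl)(C(C)C)C(C)C
Why: Statistical mono-silylation of a symmetric hydroquinone can give only one mono-ether, which should be separable from diol and bis-ether; the bulky silyl ether is chosen to survive bases and organometallics later.

**Step 4**
Reactants: 6 2,5-dimethyl-4-[(triisopropylsilyl)oxy]phenol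
Product: 7 2-hydroxy-3,6-dimethyl-5-[(triisopropylsilyl)oxy]benzaldehyde
Conditions: MgCl2, Et3N, (CH2O)n, MeCN, reflux; aq. HCl
Reagents that add atoms: paraformaldehyde (as formaldehyde), C=O
Why: Magnesium-phenoxide-directed ortho-formylation (Casnati–Skattebøl) delivers CHO only ortho to the free OH, and the single free ortho position is the one flanked by the methyl group.

**Step 5**
Reactants: 7 2-hydroxy-3,6-dimethyl-5-[(triisopropylsilyl)oxy]benzaldehyde
Product: 8 3,6-dimethyl-4-[(triisopropylsilyl)oxy]-2-vinylphenol
Conditions: Ph3PCH3Br, KOtBu (3 equiv), THF, 0 °C → rt; aq. NH4Cl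
Reagents that add atoms: methyltriphenylphosphonium bromide, C[P+](c1ccccc1)(c1ccccc1)c1ccccc1.[Br-]
Why: Wittig methylenation with excess ylide converts the salicylaldehyde (as its phenoxide) into the ortho-vinylphenol needed for ring closure.

**Step 6**
Reactants: 9 (R)-citronellyl bromide; 10 propyne
Product: 12 (6S)-6,10-dimethylundec-9-en-1-yne, via 1,3-dilithiopropyne 11 (not isolated)
Conditions: n-BuLi (2 equiv), TMEDA, Et2O–hexane, −78 → 0 °C; then 9, THF, −78 °C → rt; aq. NH4Cl
Reagents that add atoms: none
Why: Propargylation of an alkyl halide with the propyne dianion: the sp3 carbanion end of 11 displaces the primary bromide (SN2) and the acetylide end is protonated on work-up, leaving the stereocentre untouched two carbons away.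

**Step 7**
Reactants: 12 (6S)-6,10-dimethylundec-9-en-1-yne
Product: 14 (4S)-4-methylnon-8-yn-1-ol, via ynal 13 (not isolated)
Conditions: O3, CH2Cl2–MeOH, −78 °C (stopped at consumption of 12); then NaBH4, −78 °C → rt
Reagents that add atoms: ozone, O=[O+][O-]
Why: Ozonolysis with reductive work-up cleaves the electron-rich trisubstituted alkene much faster than the terminal alkyne, and NaBH4 reduces the peroxidic intermediates and aldehyde 13 to the primary alcohol.

**Step 8**
Reactants: 14 (4S)-4-methylnon-8-yn-1-ol
Product: 15 (6S)-9-bromo-6-methylnon-1-yne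
Conditions: CBr4, PPh3, CH2Cl2, 0 °C
Reagents that add atoms: carbon tetrabromide, BrC(Br)(Br)Br
Why: Appel bromination converts the primary alcohol into the bromide under neutral conditions that leave the terminal alkyne alone.

**Step 9**
Reactants: 15 (6S)-9-bromo-6-methylnon-1-yne
Product: 18 (2E,7S)-10-bromo-3,7-dimethyldec-2-en-1-ol, via alkenyldimethylalane 16 (not isolated), via lithium alkenylalanate 17 (not isolated)
Conditions: AlMe3 (2.5 equiv), Cp2ZrCl2 (0.25 equiv), CH2Cl2, 0 °C → rt; volatiles removed; n-BuLi, THF–hexane, −78 °C; (CH2O)n, −78 °C → rt; aq. HCl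
Reagents that add atoms: trimethylaluminium, C[Al](C)C; paraformaldehyde (as formaldehyde), C=O
Why: Zirconium-catalysed methylalumination (Negishi carboalumination) adds CH3 and Al syn across the terminal alkyne with Al on the terminal carbon, and the alanate is hydroxymethylated with retention, which fixes the 2E geometry.

**Step 10**
Reactants: 18 (2E,7S)-10-bromo-3,7-dimethyldec-2-en-1-ol
Product: 19 (2E,7S)-10-bromo-3,7-dimethyldec-2-en-1-yl methyl carbonate
Conditions: ClCO2Me, pyridine, CH2Cl2, 0 °C
Reagents that add atoms: methyl chloroformate, COC(Cl)=O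
Why: Acylation of the allylic alcohol gives the carbonate leaving group, which later releases its own base (methoxide) on ionisation.

**Step 11**
Reactants: 19 (2E,7S)-10-bromo-3,7-dimethyldec-2-en-1-yl methyl carbonate; 8 3,6-dimethyl-4-[(triisopropylsilyl)oxy]-2-vinylphenol
Product: 20 {4-[(3S,7S)-10-bromo-3,7-dimethyldec-1-en-3-yl]oxy-2,5-dimethyl-3-vinylphenoxy}triisopropylsilane
Conditions: Pd2(dba)3·CHCl3 (2 mol %), (S,S)-DACH-phenyl Trost ligand (6 mol %), CH2Cl2, rt
Reagents that add atoms: none
Why: Tsuji–Trost asymmetric allylic etherification: zerovalent palladium ionises the geometrically pure (E)-carbonate to one π-allyl complex, the phenoxide of 8 attacks the more substituted terminus inside the chiral pocket, and the ligand alone selects the face that gives the 3S tertiary ether, the remote C7 centre having no influence.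

**Step 12**
Reactants: 20 {4-[(3S,7S)-10-bromo-3,7-dimethyldec-1-en-3-yl]oxy-2,5-dimethyl-3-vinylphenoxy}triisopropylsilane
Product: 21 {[(2S)-2-[(4S)-7-bromo-4-methylheptyl]-2,5,8-trimethyl-2H-chromen-6-yl]oxy}triisopropylsilane
Conditions: second-generation Grubbs catalyst (H2IMes)(PCy3)Cl2Ru=CHPh (5 mol %), CH2Cl2, 40 °C
Reagents that add atoms: none
Why: Ring-closing olefin metathesis of the two terminal vinyl groups closes the six-membered pyran ring at C3=C4 and expels ethene without touching the C2–O bond, so the quaternary centre is preserved.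

**Step 13**
Reactants: 21 {[(2S)-2-[(4S)-7-bromo-4-methylheptyl]-2,5,8-trimethyl-2H-chromen-6-yl]oxy}triisopropylsilane; 4 (2S)-6-methylheptan-2-yl 4-methylbenzenesulfonate
Product: 23 triisopropyl{[(2S)-2,5,8-trimethyl-2-[(4R,8R)-4,8,12-trimethyltridecyl]-2H-chromen-6-yl]oxy}silane, via Grignard reagent 22 (not isolated)
Conditions: Mg, THF, rt → 40 °C; then added to 4 (1.5 equiv), CuI (10 mol %), TMEDA (20 mol %), LiOMe (1 equiv), THF, 0 °C; aq. NH4Cl
Reagents that add atoms: none
Why: Grignard reagent 22 transmetalates to an alkylcuprate of monovalent copper, which attacks the secondary C–OTs carbon of 4 from the rear (SN2-type oxidative addition) to give a dialkyl species of trivalent copper that reductively eliminates the C7'–C8' bond. The closest known reaction type is the copper-catalysed Kumada-type alkyl–alkyl coupling of non-activated secondary alkyl tosylates with alkyl Grignard reagents, which runs with inversion. No ring is closed. The new stereocentre C8' is controlled by the S configuration of 4 (from 1) through inversion, giving 8'R, while C2 and C4' are spectators. The step needs substitution to outrun E2 elimination of the tosylate and β-hydride loss, which the unhindered methyl carbinol carbon and the TMEDA/LiOMe-modified cuprate at 0 °C should secure, and it needs the allylic aryl ether O1–C2 and the silyl ether to stay intact, which the quaternary C2, the poor phenoxide leaving group and the bulky silyl group should secure.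

**Step 14**
Reactants: 23 triisopropyl{[(2S)-2,5,8-trimethyl-2-[(4R,8R)-4,8,12-trimethyltridecyl]-2H-chromen-6-yl]oxy}silane
Product: 24 (2S)-2,5,8-trimethyl-2-[(4R,8R)-4,8,12-trimethyltridecyl]-2H-chromen-6-ol
Conditions: Bu4NF, AcOH, THF, 0 °C, argon
Reagents that add atoms: none
Why: Fluoride-mediated desilylation of the aryl silyl ether, buffered with acetic acid so that the oxidation-prone phenoxide is protonated at once, frees the C6 phenol without affecting the chromene or any stereocentre.

**Compound list**

1 | (S)-propylene oxide | C[C@H]1CO1 | starting material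
2 | isopentylmagnesium bromide (solution) | CC(C)CC[Mg]Br | starting material
3 | (2S)-6-methylheptan-2-ol | C[C@H](O)CCCC(C)C | intermediate
4 | (2S)-6-methylheptan-2-yl 4-methylbenzenesulfonate | C[C@H](OS(=O)(=O)c1ccc(C)cc1)CCCC(C)C | intermediate
5 | 2,5-dimethylbenzene-1,4-diol | Cc1cc(O)c(C)cc1O | starting material
6 | 2,5-dimethyl-4-[(triisopropylsilyl)oxy]phenol | Cc1cc(O[Si](C(C)C)(C(C)C)C(C)C)c(C)cc1O | intermediate
7 | 2-hydroxy-3,6-dimethyl-5-[(triisopropylsilyl)oxy]benzaldehyde | O=Cc1c(C)c(O[Si](C(C)C)(C(C)C)C(C)C)cc(C)c1O | intermediate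
8 | 3,6-dimethyl-4-[(triisopropylsilyl)oxy]-2-vinylphenol | C=Cc1c(C)c(O[Si](C(C)C)(C(C)C)C(C)C)cc(C)c1O | intermediate
9 | (R)-citronellyl bromide, (6R)-8-bromo-2,6-dimethyloct-2-ene | BrCC[C@H](C)CCC=C(C)C | starting material
10 | propyne | CC#C | starting material
11 | 1,3-dilithiopropyne | [Li]CC#C[Li] | intermediate
12 | (6S)-6,10-dimethylundec-9-en-1-yne | C#CCCC[C@H](C)CCC=C(C)C | intermediate
13 | (4S)-4-methylnon-8-ynal | C#CCCC[C@H](C)CCC=O | intermediate
14 | (4S)-4-methylnon-8-yn-1-ol | C#CCCC[C@H](C)CCCO | intermediate
15 | (6S)-9-bromo-6-methylnon-1-yne | C#CCCC[C@H](C)CCCBr | intermediate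
16 | [(1E,6S)-9-bromo-2,6-dimethylnon-1-en-1-yl]dimethylalane | C[Al](C)/C=C(\C)CCC[C@H](C)CCCBr | intermediate
17 | lithium butyl[(1E,6S)-9-bromo-2,6-dimethylnon-1-en-1-yl]dimethylalanate | [Li+].CCCC[Al-](C)(C)/C=C(\C)CCC[C@H](C)CCCBr | intermediate
18 | (2E,7S)-10-bromo-3,7-dimethyldec-2-en-1-ol | OC/C=C(\C)CCC[C@H](C)CCCBr | intermediate
19 | (2E,7S)-10-bromo-3,7-dimethyldec-2-en-1-yl methyl carbonate | COC(=O)OC/C=C(\C)CCC[C@H](C)CCCBr | intermediate
20 | {4-[(3S,7S)-10-bromo-3,7-dimethyldec-1-en-3-yl]oxy-2,5-dimethyl-3-vinylphenoxy}triisopropylsilane | C=Cc1c(C)c(O[Si](C(C)C)(C(C)C)C(C)C)cc(C)c1O[C@@](C)(CCC[C@H](C)CCCBr)C=C | intermediate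
21 | {[(2S)-2-[(4S)-7-bromo-4-methylheptyl]-2,5,8-trimethyl-2H-chromen-6-yl]oxy}triisopropylsilane | Cc1cc(O[Si](C(C)C)(C(C)C)C(C)C)c(C)c2c1O[C@@](C)(CCC[C@H](C)CCCBr)C=C2 | intermediate
22 | Grignard reagent of 21 (C7'–MgBr) | Cc1cc(O[Si](C(C)C)(C(C)C)C(C)C)c(C)c2c1O[C@@](C)(CCC[C@H](C)CCC[Mg]Br)C=C2 | intermediate
23 | triisopropyl{[(2S)-2,5,8-trimethyl-2-[(4R,8R)-4,8,12-trimethyltridecyl]-2H-chromen-6-yl]oxy}silane | Cc1cc(O[Si](C(C)C)(C(C)C)C(C)C)c(C)c2c1O[C@@](C)(CCC[C@H](C)CCC[C@H](C)CCCC(C)C)C=C2 | intermediate
24 | (2S)-2,5,8-trimethyl-2-[(4R,8R)-4,8,12-trimethyltridecyl]-2H-chromen-6-ol | Cc1cc(O)c(C)c2c1O[C@@](C)(CCC[C@H](C)CCC[C@H](C)CCCC(C)C)C=C2 | target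

**Step count.** Total: 14 steps. Longest linear sequence: 9 steps (steps 6–14, from 9 to 24). Steps 1–2 and steps 3–5 are side branches.

**Steps most likely to fail**

1. Step 13. E2 elimination of the secondary tosylate and β-hydride loss from the alkylcopper intermediate may outrun substitution, and Wurtz dimerisation may consume the bromide during magnesium insertion. The fallback replaces the organocopper coupling by sulfone-anion alkylation and reductive desulfonylation; it sets out from 21 and comes back at 23. Bromide 21 would be treated with PhSO2Na in DMF at 60 °C to give {[(2S)-2-[(4S)-4-methyl-7-(phenylsulfonyl)heptyl]-2,5,8-trimethyl-2H-chromen-6-yl]oxy}triisopropylsilane F1. Deprotonation with n-BuLi in THF–DMPU at −78 °C and alkylation with tosylate 4 (SN2, inversion at C8') should give the C7'-phenylsulfonyl derivative of 23 F2 as a mixture of C7' epimers. Sodium amalgam (Na/Hg) with Na2HPO4 in MeOH–THF at −20 °C should then remove the sulfonyl group and converge both epimers on 23.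

2. Step 11. Attack at the unsubstituted allyl terminus (linear ether) and poor enantioface discrimination are possible, because the phenol oxygen is flanked by a methyl and a vinyl group. The fallback gives up catalyst control for a non-selective annulation followed by separation; it sets out from 18 and 6 and comes back at 21. Alcohol 18 would be oxidised with MnO2 in CH2Cl2 to (2E,7S)-10-bromo-3,7-dimethyldec-2-enal F3. Heating F3 with phenol 6, PhB(OH)2 and AcOH in toluene under water removal should give the chromene through an ortho-quinone methide and oxa-6π electrocyclisation, as 21 together with its (2R)-epimer F4. The two would be separated by preparative HPLC on a chiral stationary phase.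

3. Step 9. The primary bromide may be lost at the alanate stage (alkylation or halogen–metal exchange), and hydroxymethylation may be incomplete. The fallback builds the trisubstituted alkene by carbonyl olefination instead of carbometalation; it sets out from 14 and comes back at 18. Alkynol 14 would be hydrated with Ph3PAuNTf2 (cat.) in aqueous dioxane to (6S)-9-hydroxy-6-methylnonan-2-one F5. Horner–Wadsworth–Emmons reaction with triethyl phosphonoacetate and NaH in THF should give ethyl (2E,7S)-10-hydroxy-3,7-dimethyldec-2-enoate F6, with the minor ethyl (2Z,7S)-10-hydroxy-3,7-dimethyldec-2-enoate F7 removed by chromatography. Appel bromination (CBr4, PPh3) would give ethyl (2E,7S)-10-bromo-3,7-dimethyldec-2-enoate F8, and i-Bu2AlH in CH2Cl2 at −78 °C would reduce it to 18.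

**Further compounds**

F1 | step 13 | {[(2S)-2-[(4S)-4-methyl-7-(phenylsulfonyl)heptyl]-2,5,8-trimethyl-2H-chromen-6-yl]oxy}triisopropylsilane | Cc1cc(O[Si](C(C)C)(C(C)C)C(C)C)c(C)c2c1O[C@@](C)(CCC[C@H](C)CCCS(=O)(=O)c1ccccc1)C=C2
F2 | step 13 | C7'-phenylsulfonyl derivative of 23 (C7' epimers) | Cc1cc(O[Si](C(C)C)(C(C)C)C(C)C)c(C)c2c1O[C@@](C)(CCC[C@H](C)CCC([C@H](C)CCCC(C)C)S(=O)(=O)c1ccccc1)C=C2
F3 | step 11 | (2E,7S)-10-bromo-3,7-dimethyldec-2-enal | O=C/C=C(\C)CCC[C@H](C)CCCBr
F4 | step 11 | {[(2R)-2-[(4S)-7-bromo-4-methylheptyl]-2,5,8-trimethyl-2H-chromen-6-yl]oxy}triisopropylsilane | Cc1cc(O[Si](C(C)C)(C(C)C)C(C)C)c(C)c2c1O[C@](C)(CCC[C@H](C)CCCBr)C=C2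
F5 | step 9 | (6S)-9-hydroxy-6-methylnonan-2-one | CC(=O)CCC[C@H](C)CCCO
F6 | step 9 | ethyl (2E,7S)-10-hydroxy-3,7-dimethyldec-2-enoate | CCOC(=O)/C=C(\C)CCC[C@H](C)CCCO
F7 | step 9 | ethyl (2Z,7S)-10-hydroxy-3,7-dimethyldec-2-enoate | CCOC(=O)/C=C(/C)CCC[C@H](C)CCCO
F8 | step 9 | ethyl (2E,7S)-10-bromo-3,7-dimethyldec-2-enoate | CCOC(=O)/C=C(\C)CCC[C@H](C)CCCBr
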